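# Proposed synthesis of CNP0432723.3 (compound 40) by acyloin ring expansion of a cyclopenta[c]pyranone

Atoms carry the 1H-isochromene numbers of 40 throughout (C1, O2, C3, C4, C4a, C5–C8, C8a). In the cyclopentene intermediates the ring carbon between C5 and C8 is the future C6. TBS = tert-butyldimethylsilyl, TES = triethylsilyl.

## The problem

Compound 40 is an 8,8a-dihydro-1H-isochromen-6(7H)-one. A cyclohexenone (ring A, C4a–C8a) shares the C4a–C8a bond with a 1H-pyran (ring B: C1, O2, C3, C4). The two rings are tied together by the push–pull chain O2–C3=C4–C4a=C5(Cl)–C6=O, which runs on into the E-butenyl side chain at C3.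

Ring A carries three contiguous stereocentres: the quaternary methyl carbinol C7, the secondary carbinol C8 and the ring-fusion methine C8a. The C7 hydroxyl, the C8 hydroxyl and the C8a–C1 bond all lie on one face. Such an all-cis array cannot be built by letting each reagent approach anti to its neighbour. The C8a–C1 bond has to be delivered from the face of an existing oxygen. After that, C8 and C8a together can send a nucleophile to the opposite face of a neighbouring carbonyl group, and that centre can be relayed to C7.

The side chain holds three more stereocentres, the S tertiary carbinol and the trans-(2S,3S)-3-methyltetrahydrofuran. They are too remote from the core for mutual control, so the chain must be made separately as one enantiomer and joined through the C3–vinyl bond. Within the chain, the ring oxygen can direct the carbinol by chelation.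

The finished molecule tolerates little. The vinylogous ester is opened by aqueous acid and by nucleophiles. The tertiary allylic alcohol ionises to an oxygen-stabilised pentadienyl cation. The C6/C7 α-ketol with its β-hydroxyl at C8 undergoes acyloin shifts and retro-aldol cleavage in base.

A ring-B lactone precursor has a further trap. Its C4 methylene becomes a vinylogous β-dicarbonyl position as soon as a ketone is conjugated with C4a=C5. This decides when the lactone carbonyl may appear and how C3 can be functionalised.

The feature that opens the key step is the pair C6 ketone/C7 tertiary methyl carbinol in ring A. A 2-hydroxy-2-methylcyclohexanone is what a 1-acetylcyclopentanol gives on acyloin ring enlargement, with C8 as the migrating carbon.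

## Retrosynthesis

**40 ⇒ 39 ⇒ 38.** The last bonds removed are the three O–Si bonds (O7, O8, side-chain oxygen) and C5–Cl. Chlorine is placed late because C5 is the most nucleophilic carbon of the finished dienone, and because a chlorine on the vinylic carbon would interfere with the ring enlargement. Silyl ethers are chosen as the only protecting groups so that the final unmasking needs buffered fluoride and neither acid nor base. Compound 38 differs from the target only by chlorine and three silyl groups.

**38 ⇒ 35 + 36 (from 34).** The C3–alkenyl bond is cut. The obvious neighbour, an enol sulfonate of lactone 19 coupled with stannane 34, is set aside. Deprotonation of 19 at C4 gives an ambident dienolate that should be sulfonylated at the ketone oxygen O6, as β-keto esters are. The plan uses this bias instead. Silylation at O6 gives 35, in which C3 is an unsaturated lactone carbonyl without an α-hydrogen. The alkenyllithium 36 can add there, and mild acid then expels water and the O6 silyl group. The precursors are a side-chain-free bicyclic lactone and an independent fragment. The forward step must stop at mono-addition.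

**35 ⇒ 19 ⇒ 18 (key step).** After removal of the two triethylsilyl groups, the C7–C8 bond of 19 is cut and reconnected as the C6–C8 bond of the 1-acetylcyclopentenol 18. This trades the six-membered α-ketol for a cyclopentene carbinol whose configuration arises by simple steric approach to a ketone. The forward shift must move C8 and not the vinylic C5, and must place the C7 hydroxyl cis to the C8 oxygen. Both follow from the chelated syn conformer and from reversibility.

**18 ⇒ 17 ⇒ 16.** The O2–C3 lactone bond is traced back to the diol 17 (oxidation at C3, then ring closure by the C1 hydroxyl), and 17 to the tris-silyl ether 16. The lactone carbonyl is introduced only here. In any earlier enone the C4 hydrogens, flanked by the lactone carbonyl and the vinylogous ketone, would be removed by the organolithium needed for the carbinol. In 18 the carbinol carbon insulates them. The forward oxidation must pick the less hindered of two primary alcohols.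

**16 ⇒ 12 + 14 (from 13).** The bond between the future C6 and the acetyl carbon is cut. An acyl anion equivalent adds to enone 12 from the face opposite the C8 silyloxy group and the C8a arm, which are cis to each other. The hydroxyl therefore comes out cis to the C8 oxygen, as the key step requires. Compound 12 has two stereocentres and no quaternary carbon.

**12 ⇒ 11 ⇒ 10 ⇒ 9.** These are functional-group changes only: silylation, chemoselective oxidation of the one allylic alcohol, and hydrolysis of an acetonide. The C8 oxygen and the oxygen that becomes the C6 ketone are carried as one cis-diol acetonide, so no C–H oxidation is needed on the ring.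

**9 ⇒ 7 ⇒ 6.** The C8a–C1 bond is cut as a Still–Wittig [2,3]-shift of the stannylmethyl ether 7. This is the contra-steric step. The shift is suprafacial and therefore places the CH2O arm on the face of the departing C5 oxygen, which is the face of the C8 oxygen. It also moves the double bond to C4a=C5, where the enone needs it. Intermolecular conjugate addition or enolate oxidation would give the trans isomer and require an inversion.

**6 ⇒ 5 ⇒ 2 + 4 (from 3) ⇒ 1.** The C4a–C4 bond is cut as a Suzuki–Miyaura coupling of the α-iodoenone 2 with the alkylborane 4. A convex-face hydride reduction then sets the hydroxyl of 6 cis to the dioxolane. Enone 1 supplies C8 and the absolute configuration from the chiral pool. A Pauson–Khand cyclisation of an ester-tethered enyne would reach a bicyclic enone lactone faster, but it was not adopted for three reasons: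
- ester tethers and 1,7-enynes cyclise poorly;
- the product is exactly the acidic enone lactone that cannot take the later organolithium addition;
- its C8 oxygen would have to be introduced trans and inverted.

**34 ⇒ 33 ⇒ 32 ⇒ 31.** Fragment 2 is traced back through the C–Sn bond (hydrostannylation of the alkyne), the O–Si bond, and the carbinol–alkyne bond to the methyl ketone 31. Addition of an ethynyl Grignard reagent to the magnesium chelate of 31 should give the S carbinol.

**31 ⇒ 29 ⇒ 27 ⇒ 25 ⇒ 20 + 21.** The acetyl group is an ozonolysed isopropenyl group (29). The O1'–C5' bond is an intramolecular etherification of diol 27. The diol comes from selective hydroboration of dienol 25. The C2'–C3' bond of 25 is an anti-selective crotylboration of 21 with the borane 23 made from 20. It sets both ring stereocentres in one step, trans as required.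

## Roads not taken

**Alternative 1:** ring B closed last by elimination and oxa-conjugate addition. The cut is O2–C1 together with the C8a–H bond of the acetonide A1 of the target. In the forward step an amidine base removes the C8a hydrogen of the acetate A2 and expels acetate to give the methylene dienone A3. The enol oxygen of the C3 ketone then adds to C1 and C8a is reprotonated.
- Merits: both C8a epimers of A2 converge; chlorine, side chain and diol are in place before the ring closes. In convergence this road is better than the chosen one.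
- Weak points: C8a is set by one protonation of an extended enolate, so the triad rests on that event and on a separate asymmetric oxidation for C7/C8. A3 is a reactive cross-conjugated trienone exposed to base and nucleophiles. The last step would be acid cleavage of a hindered acetonide beside the acid-labile tertiary allylic alcohol.
- Against this, the chosen plan fixes C8a by a stereospecific sigmatropic shift, relays it to C7 by a stereospecific 1,2-shift, and ends with fluoride.

**Alternative 2:** ring A closed by a carbene-catalysed crossed benzoin reaction. The cut is C6–C7 of the silyl ether A4. In the forward step a chiral triazolium-derived carbene turns the aldehyde of the keto aldehyde A5 into an acyl anion equivalent that adds to the C7 methyl ketone.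
- Merits: quaternary carbinol and ring A form in one catalytic step with the whole side chain attached, and only chlorination and desilylation remain. In step count after the key step this road is shorter.
- Weak points: the aldehyde of A5 is the end of a push–pull dienal. It is a poor electrophile for the carbene and is prone to extended-enal redox pathways. The exocyclic double bond must hold the E geometry. C8 is α to the ketone and can epimerise or eliminate under the basic conditions. The C7 configuration depends on the catalyst matching the C8 stereocentre.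
- Against this, the chosen plan forms C7 from a centre made by steric approach to a cyclopentenone, and its key substrate is a stable lactone.

**Alternative 3:** ring A closed by vinylogous C-acylation. The cut is C5–C6 of the protected dienone A6. In the forward step the acid A7 is converted to its chloride under neutral conditions with an α-chloroenamine reagent, and the exocyclic methylene carbon of the dienol ether attacks it.
- Merits: the C7/C8 diol with its quaternary centre is made early and carried as a robust acetonide. The closure occurs at the nucleophilic terminus of a dienol ether and gives the complete chromophore in the ring-forming step, which the chosen plan reaches only two steps after its key step.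
- Weak points: A7 contains a cross-conjugated methylene pyran that is very acid-sensitive and can isomerise into the ring. The acid chloride sits on a fully substituted α-alkoxy carbon and can lose carbon monoxide. Hydrogen chloride is released next to the dienol ether. The acetonide again has to come off in acid at the end.
- Against this, the chosen plan keeps electron-rich dienol ethers out of the sequence until step 20 and needs no acid-labile diol protection.

Key step: step 12

Remark 1: the crotylborane made from (−)-B-methoxydiisopinocampheylborane, (−)-Ipc2BOMe (from (+)-α-pinene), is assumed to add to aldehyde 21 with the same facial sense as to other aldehydes, which gives the (3S,4S) alcohol 25.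
Remark 2: enone 1 is taken as the commercial isopropylidene-protected cyclopentenone derived from D-ribose.

## Steps

**Fragment 1 and key step (steps 1–12)**

Step 1
Reactants: 1 (3aR,6aR)-2,2-dimethyl-3a,6a-dihydro-4H-cyclopenta[d][1,3]dioxol-4-one
Product: 2 (3aR,6aR)-5-iodo-2,2-dimethyl-3a,6a-dihydro-4H-cyclopenta[d][1,3]dioxol-4-one
Conditions: I2, pyridine, CH2Cl2, 0 °C to rt
Reagents that add atoms: iodine, [I][I]
Why: α-Iodination of an enone by conjugate addition of pyridine, iodination of the enolate and elimination; the two stereocentres are not touched.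

Step 2
Reactants: 2 (3aR,6aR)-5-iodo-2,2-dimethyl-3a,6a-dihydro-4H-cyclopenta[d][1,3]dioxol-4-one; 3 tert-butyl(dimethyl)(vinyloxy)silane
Product: 5 (3aR,6aR)-5-[2-(tert-butyldimethylsilyloxy)ethyl]-2,2-dimethyl-3a,6a-dihydro-4H-cyclopenta[d][1,3]dioxol-4-one, via alkylborane 4 (not isolated)
Conditions: 3, 9-BBN, THF, 0 °C to rt; then 2, PdCl2(dppf) (cat.), AsPh3, Cs2CO3, DMF/THF/H2O, rt
Reagents that add atoms: none
Why: Hydroboration of the enol ether places boron on the terminal carbon, and the B-alkyl Suzuki–Miyaura coupling with an α-iodoenone proceeds at room temperature with a mild base after oxidative addition of zerovalent palladium to the C–I bond. The coupling forms the C4a–C4 bond and leaves C3 at the alcohol oxidation level, so that no acidic C4 hydrogen exists in the later enone.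

Step 3
Reactants: 5 (3aR,6aR)-5-[2-(tert-butyldimethylsilyloxy)ethyl]-2,2-dimethyl-3a,6a-dihydro-4H-cyclopenta[d][1,3]dioxol-4-one
Product: 6 (3aS,4S,6aR)-5-[2-(tert-butyldimethylsilyloxy)ethyl]-2,2-dimethyl-4,6a-dihydro-3aH-cyclopenta[d][1,3]dioxol-4-ol
Conditions: NaBH4, CeCl3·7H2O, MeOH, −78 °C
Reagents that add atoms: none
Why: Luche 1,2-reduction of the enone; hydride enters from the convex face opposite the dioxolane, so the new hydroxyl is cis to both acetonide oxygens.

Step 4
Reactants: 6 (3aS,4S,6aR)-5-[2-(tert-butyldimethylsilyloxy)ethyl]-2,2-dimethyl-4,6a-dihydro-3aH-cyclopenta[d][1,3]dioxol-4-ol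
Product: 7 tributylstannylmethyl ether of 6
Conditions: KH, THF, 0 °C; Bu3SnCH2I, rt
Reagents that add atoms: (iodomethyl)tributylstannane, CCCC[Sn](CCCC)(CCCC)CI
Why: Williamson etherification of the potassium alkoxide with a primary iodide; the carbinol configuration is retained.

Step 5
Reactants: 7 tributylstannylmethyl ether of 6
Product: 9 {5-[2-(tert-butyldimethylsilyloxy)ethyl]-2,2-dimethyl-4,6a-dihydro-3aH-cyclopenta[d][1,3]dioxol-4-yl}methanol with the hydroxymethyl group cis to the dioxolane oxygens, via lithiomethyl ether 8 (not isolated)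
Conditions: n-BuLi, THF, −78 °C; then H2O
Reagents that add atoms: none
Why: Tin–lithium exchange gives the α-alkoxymethyllithium, which undergoes the Still–Wittig [2,3]-sigmatropic rearrangement. The shift is suprafacial, so the CH2O carbon is delivered to C8a on the face that the oxygen leaves, which is cis to the C8 oxygen; the double bond moves to C4a=C5.

Step 6
Reactants: 9 {5-[2-(tert-butyldimethylsilyloxy)ethyl]-2,2-dimethyl-4,6a-dihydro-3aH-cyclopenta[d][1,3]dioxol-4-yl}methanol
Product: 10 (1S,2R,3S)-4-(2-hydroxyethyl)-3-(hydroxymethyl)cyclopent-4-ene-1,2-diol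
Conditions: CF3CO2H/H2O/THF, 0 °C to rt
Reagents that add atoms: none
Why: Aqueous acid hydrolyses the acetonide and the primary silyl ether; the allylic C–O bond is deactivated towards ionisation by the neighbouring oxygen-bearing carbon.

Step 7
Reactants: 10 (1S,2R,3S)-4-(2-hydroxyethyl)-3-(hydroxymethyl)cyclopent-4-ene-1,2-diol
Product: 11 (4S,5R)-5-hydroxy-3-(2-hydroxyethyl)-4-(hydroxymethyl)cyclopent-2-en-1-one
Conditions: MnO2 (activated), acetone, rt
Reagents that add atoms: none
Why: MnO2 oxidises the allylic secondary alcohol and leaves the saturated secondary and primary alcohols; this fixes the ketone at the future C6 without C–H oxidation.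

Step 8
Reactants: 11 (4S,5R)-5-hydroxy-3-(2-hydroxyethyl)-4-(hydroxymethyl)cyclopent-2-en-1-one
Product: 12 (4S,5R)-5-(tert-butyldimethylsilyloxy)-3-[2-(tert-butyldimethylsilyloxy)ethyl]-4-[(tert-butyldimethylsilyloxy)methyl]cyclopent-2-en-1-one
Conditions: TBSOTf, 2,6-lutidine, CH2Cl2, −78 to 0 °C
Reagents that add atoms: tert-butyldimethylsilyl trifluoromethanesulfonate, CC(C)(C)[Si](C)(C)OS(=O)(=O)C(F)(F)F
Why: Exhaustive O-silylation with a silyl triflate and a hindered base; no stereocentre is affected.

Step 9
Reactants: 12 (4S,5R)-5-(tert-butyldimethylsilyloxy)-3-[2-(tert-butyldimethylsilyloxy)ethyl]-4-[(tert-butyldimethylsilyloxy)methyl]cyclopent-2-en-1-one; 13 ethyl vinyl ether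
Product: 16 1-{(1S,4S,5R)-5-(tert-butyldimethylsilyloxy)-3-[2-(tert-butyldimethylsilyloxy)ethyl]-4-[(tert-butyldimethylsilyloxy)methyl]-1-hydroxycyclopent-2-en-1-yl}ethanone, via 1-ethoxyvinyllithium 14 (not isolated), via enol ether adduct 15 (not isolated)
Conditions: 13, t-BuLi, THF, −78 to 0 °C; then 12, THF, −78 °C; then 0.5 M HCl, THF, 0 °C
Reagents that add atoms: water, O
Why: 1,2-Addition of an acyl anion equivalent to a β,β-disubstituted enone, then hydrolysis of the enol ether to the methyl ketone. The C8 silyloxy group and the C8a arm are cis and shield one face, so the nucleophile enters from the other and the new hydroxyl is cis to the C8 oxygen.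

Step 10
Reactants: 16 1-{(1S,4S,5R)-5-(tert-butyldimethylsilyloxy)-3-[2-(tert-butyldimethylsilyloxy)ethyl]-4-[(tert-butyldimethylsilyloxy)methyl]-1-hydroxycyclopent-2-en-1-yl}ethanone
Product: 17 1-[(1S,4S,5R)-5-(tert-butyldimethylsilyloxy)-1-hydroxy-3-(2-hydroxyethyl)-4-(hydroxymethyl)cyclopent-2-en-1-yl]ethanone
Conditions: HF·pyridine, pyridine, THF, 0 °C
Reagents that add atoms: none
Why: Buffered fluoride cleaves the two primary silyl ethers much faster than the secondary one at C8, which is flanked by two substituted carbons.

Step 11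
Reactants: 17 1-[(1S,4S,5R)-5-(tert-butyldimethylsilyloxy)-1-hydroxy-3-(2-hydroxyethyl)-4-(hydroxymethyl)cyclopent-2-en-1-yl]ethanone
Product: 18 (6S,7R,7aS)-6-acetyl-7-(tert-butyldimethylsilyloxy)-6-hydroxy-4,6,7,7a-tetrahydrocyclopenta[c]pyran-3(1H)-one
Conditions: TEMPO (cat.), PhI(OAc)2, CH2Cl2, rt
Reagents that add atoms: none
Why: Oxoammonium oxidation of a 1,5-diol to the δ-lactone: the unhindered C3 alcohol is oxidised first, the aldehyde is trapped by the C1 hydroxyl as a lactol, and the lactol is oxidised further. The tertiary alcohol and the alkene are inert.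

Step 12
Reactants: 18 (6S,7R,7aS)-6-acetyl-7-(tert-butyldimethylsilyloxy)-6-hydroxy-4,6,7,7a-tetrahydrocyclopenta[c]pyran-3(1H)-one
Product: 19 (7R,8R,8aS)-8-(tert-butyldimethylsilyloxy)-7-hydroxy-7-methyl-4,7,8,8a-tetrahydro-1H-isochromene-3,6-dione
Conditions: Al(OC(CH3)3)3, toluene, 80 °C
Reagents that add atoms: none
Why: Al(OC(CH3)3)3 exchanges one alkoxide for the tertiary hydroxyl of 18 and binds the acetyl oxygen, so that both oxygens are held syn in a five-membered aluminium chelate. In this chelate the bonds from the carbinol carbon (future C6) to C8 and to C5 stand on opposite sides of the acetyl plane; the C8 bond shifts with its electron pair to the acetyl carbon while the carbinol carbon becomes the C6 carbonyl, which is the α-ketol (acyloin) rearrangement known from the D-homoannulation of 17-hydroxy-20-oxo steroids. Ring A is therefore formed by a 1,2-shift that enlarges the cyclopentene to a cyclohexenone and not by a cyclisation, with C7–C8 as the one new skeletal bond. The new stereocentre C7 is set by the substrate: the shift is suprafacial with retention at C8, and C8 enters the acetyl face that the chelate turns towards it, so the former carbonyl oxygen ends up cis to the C8 silyloxy group (7R) and the methyl group trans. The selectivity needed is migration of C8 and not of the vinylic C5; the shift is reversible, and only C8 migration gives a ketone conjugated with C4a=C5 in an unstrained six-membered ring, so equilibration should lead to 19, while the C5-shifted isomer is unconjugated and can return to 18. The hydroxyl/silyloxy cis relationship from step 9 is what puts C8 on the reacting face of the chelated conformer. The lactone, the silyl ether and C8a are spectators.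

**Fragment 2 (steps 13–19)**

Step 13
Reactants: 20 (E)-but-2-ene; 21 2-methylprop-2-enal (methacrolein)
Product: 25 (3S,4S)-2,4-dimethylhexa-1,5-dien-3-ol, via crotylpotassium 22 (not isolated), via crotylborane 23 (not isolated), via borinate 24 (not isolated)
Conditions: 20, KOC(CH3)3, n-BuLi, THF, −78 to −45 °C; (−)-Ipc2BOMe, −78 °C; BF3·OEt2; 21, −78 °C; then NaOH, H2O2
Reagents that add atoms: none
Why: Brown crotylboration: the (E)-crotylborane reacts through a chair transition state and gives the anti product, and the isopinocampheyl groups choose the aldehyde face. Both stereocentres of the later tetrahydrofuran are set here, trans to each other.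

Step 14
Reactants: 25 (3S,4S)-2,4-dimethylhexa-1,5-dien-3-ol
Product: 27 (3S,4S)-3,5-dimethylhex-5-ene-1,4-diol, via bisborane 26 (not isolated)
Conditions: disiamylborane (from BH3·THF and 2-methylbut-2-ene), THF, 0 °C; then NaOH, H2O2
Reagents that add atoms: hydrogen peroxide, OO
Why: The hindered dialkylborane hydroborates the monosubstituted alkene far faster than the 1,1-disubstituted one next to the carbinol; oxidation gives the anti-Markovnikov primary alcohol without touching the stereocentres.

Step 15
Reactants: 27 (3S,4S)-3,5-dimethylhex-5-ene-1,4-diol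
Product: 29 (2S,3S)-3-methyl-2-(prop-1-en-2-yl)tetrahydrofuran, via monotosylate 28 (not isolated)
Conditions: NaH, THF, 0 °C; N-tosylimidazole, 0 °C to rt
Reagents that add atoms: none
Why: The primary alkoxide is sulfonylated selectively and the secondary alkoxide displaces the tosylate in a 5-exo-tet Williamson closure. The carbinol oxygen is retained, so the anti diol gives the trans-2,3-disubstituted ring.

Step 16
Reactants: 29 (2S,3S)-3-methyl-2-(prop-1-en-2-yl)tetrahydrofuran
Product: 31 1-[(2S,3S)-3-methyltetrahydrofuran-2-yl]ethanone, via ozonide 30 (not isolated)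
Conditions: O3, CH2Cl2, −78 °C; then Me2S
Reagents that add atoms: ozone, [O-][O+]=O
Why: Ozonolysis of the 1,1-disubstituted alkene with reductive work-up gives the methyl ketone. The α-stereocentre is the thermodynamically preferred trans one, so it is not at risk under the neutral work-up.

Step 17
Reactants: 31 1-[(2S,3S)-3-methyltetrahydrofuran-2-yl]ethanone
Product: 32 (2S)-2-[(2S,3S)-3-methyltetrahydrofuran-2-yl]but-3-yn-2-ol
Conditions: HC≡CMgBr, THF, −78 to 0 °C; then aq. NH4Cl
Reagents that add atoms: ethynylmagnesium bromide, C#C[Mg]Br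
Why: Chelation-controlled Grignard addition to an α-alkoxy ketone: magnesium bridges the ring oxygen and the carbonyl oxygen, and the acetylide attacks the face that carries the C2 hydrogen and not the ring carbon C3. This gives the S carbinol.

Step 18
Reactants: 32 (2S)-2-[(2S,3S)-3-methyltetrahydrofuran-2-yl]but-3-yn-2-ol
Product: 33 triethylsilyl ether of 32
Conditions: TESOTf, 2,6-lutidine, CH2Cl2, 0 °C
Reagents that add atoms: triethylsilyl trifluoromethanesulfonate, CC[Si](CC)(CC)OS(=O)(=O)C(F)(F)F
Why: Silyl triflates silylate tertiary alcohols; the ether keeps the alkoxide out of the later organolithium step and comes off with the other silyl groups.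

Step 19
Reactants: 33 triethylsilyl ether of 32
Product: 34 tributyl{(1E,3S)-3-[(2S,3S)-3-methyltetrahydrofuran-2-yl]-3-(triethylsilyloxy)but-1-en-1-yl}stannane
Conditions: Bu3SnH, PdCl2(PPh3)2 (cat.), THF, 0 °C to rt
Reagents that add atoms: tributyltin hydride, CCCC[SnH](CCCC)CCCC
Why: Palladium-catalysed hydrostannylation of a terminal alkyne is a syn addition, and the bulky fully substituted propargylic carbon directs tin to the terminal carbon. The E-β-stannane results.

**Endgame (steps 20–23)**

Step 20
Reactants: 19 (7R,8R,8aS)-8-(tert-butyldimethylsilyloxy)-7-hydroxy-7-methyl-4,7,8,8a-tetrahydro-1H-isochromene-3,6-dione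
Product: 35 (7R,8R,8aS)-8-(tert-butyldimethylsilyloxy)-7-methyl-6,7-bis(triethylsilyloxy)-1,7,8,8a-tetrahydro-3H-isochromen-3-one
Conditions: TESOTf, Et3N, CH2Cl2, −78 to 0 °C
Reagents that add atoms: triethylsilyl trifluoromethanesulfonate, CC[Si](CC)(CC)OS(=O)(=O)C(F)(F)F
Why: Soft enolisation: the ketone oxygen is silylated and the amine removes the doubly activated C4 hydrogen, which gives the extended dienol ether conjugated with the lactone; the tertiary hydroxyl is silylated at the same time. The ketone is masked and C4 loses its acidic hydrogens in one operation.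

Step 21
Reactants: 35 (7R,8R,8aS)-8-(tert-butyldimethylsilyloxy)-7-methyl-6,7-bis(triethylsilyloxy)-1,7,8,8a-tetrahydro-3H-isochromen-3-one; 34 tributyl{(1E,3S)-3-[(2S,3S)-3-methyltetrahydrofuran-2-yl]-3-(triethylsilyloxy)but-1-en-1-yl}stannane
Product: 38 (7R,8R,8aS)-8-(tert-butyldimethylsilyloxy)-7-methyl-3-{(1E,3S)-3-[(2S,3S)-3-methyltetrahydrofuran-2-yl]-3-(triethylsilyloxy)but-1-en-1-yl}-7-(triethylsilyloxy)-8,8a-dihydro-1H-isochromen-6(7H)-one, via vinyllithium 36 (not isolated), via lactol 37 (not isolated)
Conditions: 34, n-BuLi, THF, −78 °C; then 35, −78 °C; then aq. NH4Cl; PPTS (cat.), wet THF, 0 °C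
Reagents that add atoms: none
Why: Tin–lithium exchange gives the E-alkenyllithium with retention, and it adds 1,2 to the lactone carbonyl, the only electrophilic carbonyl of 35. Mild acid then removes water from the lactol and the silyl group from O6, a Stork–Danheiser-type transposition of a vinylogous lactone, and gives the C3-alkenyl pyran dienone. No stereocentre is formed.

Step 22
Reactants: 38 (7R,8R,8aS)-8-(tert-butyldimethylsilyloxy)-7-methyl-3-{(1E,3S)-3-[(2S,3S)-3-methyltetrahydrofuran-2-yl]-3-(triethylsilyloxy)but-1-en-1-yl}-7-(triethylsilyloxy)-8,8a-dihydro-1H-isochromen-6(7H)-one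
Product: 39 5-chloro derivative of 38
Conditions: N-chlorosuccinimide, THF, 0 °C, dark
Reagents that add atoms: N-chlorosuccinimide, O=C1CCC(=O)N1Cl
Why: Electrophilic chlorination of the push–pull dienone at C5, the carbon α to the ketone and δ to the ring oxygen, followed by loss of the C5 proton. This is the position halogenated in related 6-oxoisochromene (azaphilone-type) chromophores.

Step 23
Reactants: 39 5-chloro derivative of 38
Product: 40 (7R,8R,8aS)-5-chloro-7,8-dihydroxy-3-{(1E,3S)-3-hydroxy-3-[(2S,3S)-3-methyltetrahydrofuran-2-yl]but-1-en-1-yl}-7-methyl-8,8a-dihydro-1H-isochromen-6(7H)-one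
Conditions: HF·pyridine, pyridine, THF, 0 °C to rt
Reagents that add atoms: none
Why: Buffered fluoride cleaves the three Si–O bonds without the acid that would ionise the tertiary allylic alcohol and without the base that would trigger a ketol shift or retro-aldol cleavage.

## Compound list

1 | (3aR,6aR)-2,2-dimethyl-3a,6a-dihydro-4H-cyclopenta[d][1,3]dioxol-4-one | CC1(C)O[C@@H]2C=CC(=O)[C@@H]2O1 | starting material
2 | (3aR,6aR)-5-iodo-2,2-dimethyl-3a,6a-dihydro-4H-cyclopenta[d][1,3]dioxol-4-one | CC1(C)O[C@@H]2C=C(I)C(=O)[C@@H]2O1 | intermediate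
3 | tert-butyl(dimethyl)(vinyloxy)silane | C=CO[Si](C)(C)C(C)(C)C | starting material
4 | B-[2-(tert-butyldimethylsilyloxy)ethyl]-9-borabicyclo[3.3.1]nonane | CC(C)(C)[Si](C)(C)OCCB1C2CCCC1CCC2 | intermediate
5 | (3aR,6aR)-5-[2-(tert-butyldimethylsilyloxy)ethyl]-2,2-dimethyl-3a,6a-dihydro-4H-cyclopenta[d][1,3]dioxol-4-one | CC1(C)O[C@@H]2C=C(CCO[Si](C)(C)C(C)(C)C)C(=O)[C@@H]2O1 | intermediate
6 | (3aS,4S,6aR)-5-[2-(tert-butyldimethylsilyloxy)ethyl]-2,2-dimethyl-4,6a-dihydro-3aH-cyclopenta[d][1,3]dioxol-4-ol (hydroxyl cis to the dioxolane oxygens) | CC1(C)O[C@@H]2C=C(CCO[Si](C)(C)C(C)(C)C)[C@H](O)[C@@H]2O1 | intermediate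
7 | tributylstannylmethyl ether of 6 | CC1(C)O[C@@H]2C=C(CCO[Si](C)(C)C(C)(C)C)[C@H](OC[Sn](CCCC)(CCCC)CCCC)[C@@H]2O1 | intermediate
8 | lithiomethyl ether of 6 | CC1(C)O[C@@H]2C=C(CCO[Si](C)(C)C(C)(C)C)[C@H](OC[Li])[C@@H]2O1 | intermediate
9 | {5-[2-(tert-butyldimethylsilyloxy)ethyl]-2,2-dimethyl-4,6a-dihydro-3aH-cyclopenta[d][1,3]dioxol-4-yl}methanol, hydroxymethyl cis to the dioxolane oxygens | CC1(C)O[C@@H]2[C@H](CO)C(CCO[Si](C)(C)C(C)(C)C)=C[C@@H]2O1 | intermediate
10 | (1S,2R,3S)-4-(2-hydroxyethyl)-3-(hydroxymethyl)cyclopent-4-ene-1,2-diol | OCCC1=C[C@H](O)[C@H](O)[C@@H]1CO | intermediate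
11 | (4S,5R)-5-hydroxy-3-(2-hydroxyethyl)-4-(hydroxymethyl)cyclopent-2-en-1-one | OCCC1=CC(=O)[C@H](O)[C@@H]1CO | intermediate
12 | (4S,5R)-5-(tert-butyldimethylsilyloxy)-3-[2-(tert-butyldimethylsilyloxy)ethyl]-4-[(tert-butyldimethylsilyloxy)methyl]cyclopent-2-en-1-one | CC(C)(C)[Si](C)(C)OCCC1=CC(=O)[C@H](O[Si](C)(C)C(C)(C)C)[C@@H]1CO[Si](C)(C)C(C)(C)C | intermediate
13 | ethyl vinyl ether | C=COCC | starting material
14 | 1-ethoxyvinyllithium | [Li]C(=C)OCC | intermediate
15 | 1-ethoxyvinyl carbinol from 12 (hydroxyl cis to the C8 silyloxy group) | CC(C)(C)[Si](C)(C)OCCC1=C[C@@](O)(C(=C)OCC)[C@H](O[Si](C)(C)C(C)(C)C)[C@@H]1CO[Si](C)(C)C(C)(C)C | intermediate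
16 | 1-{(1S,4S,5R)-5-(tert-butyldimethylsilyloxy)-3-[2-(tert-butyldimethylsilyloxy)ethyl]-4-[(tert-butyldimethylsilyloxy)methyl]-1-hydroxycyclopent-2-en-1-yl}ethanone | CC(C)(C)[Si](C)(C)OCCC1=C[C@@](O)(C(C)=O)[C@H](O[Si](C)(C)C(C)(C)C)[C@@H]1CO[Si](C)(C)C(C)(C)C | intermediate
17 | 1-[(1S,4S,5R)-5-(tert-butyldimethylsilyloxy)-1-hydroxy-3-(2-hydroxyethyl)-4-(hydroxymethyl)cyclopent-2-en-1-yl]ethanone | OCCC1=C[C@@](O)(C(C)=O)[C@H](O[Si](C)(C)C(C)(C)C)[C@@H]1CO | intermediate
18 | (6S,7R,7aS)-6-acetyl-7-(tert-butyldimethylsilyloxy)-6-hydroxy-4,6,7,7a-tetrahydrocyclopenta[c]pyran-3(1H)-one | O=C1CC2=C[C@@](O)(C(C)=O)[C@H](O[Si](C)(C)C(C)(C)C)[C@@H]2CO1 | intermediate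
19 | (7R,8R,8aS)-8-(tert-butyldimethylsilyloxy)-7-hydroxy-7-methyl-4,7,8,8a-tetrahydro-1H-isochromene-3,6-dione | O=C1CC2=CC(=O)[C@](C)(O)[C@H](O[Si](C)(C)C(C)(C)C)[C@@H]2CO1 | intermediate
20 | (E)-but-2-ene | C/C=C/C | starting material
21 | 2-methylprop-2-enal | CC(=C)C=O | starting material
22 | (E)-but-2-enylpotassium | C/C=C/C[K] | intermediate
23 | (E)-but-2-enyl-bis(isopinocampheyl)borane | C/C=C/CB([C@@H]1C[C@@H]2C[C@H]([C@H]1C)C2(C)C)[C@@H]1C[C@@H]2C[C@H]([C@H]1C)C2(C)C | intermediate
24 | bis(isopinocampheyl)borinate of 25 | C=C[C@H](C)[C@H](OB([C@@H]1C[C@@H]2C[C@H]([C@H]1C)C2(C)C)[C@@H]1C[C@@H]2C[C@H]([C@H]1C)C2(C)C)C(C)=C | intermediate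
25 | (3S,4S)-2,4-dimethylhexa-1,5-dien-3-ol | C=C[C@H](C)[C@H](O)C(C)=C | intermediate
26 | O,C-bis(disiamylboryl) derivative of 27 | CC(C)C(C)B(C(C)C(C)C)CC[C@H](C)[C@H](OB(C(C)C(C)C)C(C)C(C)C)C(C)=C | intermediate
27 | (3S,4S)-3,5-dimethylhex-5-ene-1,4-diol | OCC[C@H](C)[C@H](O)C(C)=C | intermediate
28 | 1-O-(4-methylbenzenesulfonyl) derivative of 27 | Cc1ccc(cc1)S(=O)(=O)OCC[C@H](C)[C@H](O)C(C)=C | intermediate
29 | (2S,3S)-3-methyl-2-(prop-1-en-2-yl)tetrahydrofuran | C[C@H]1CCO[C@@H]1C(C)=C | intermediate
30 | 3-methyl-3-[(2S,3S)-3-methyltetrahydrofuran-2-yl]-1,2,4-trioxolane (ozonide, mixture at the trioxolane carbon) | C[C@H]1CCO[C@@H]1C1(C)OCOO1 | intermediate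
31 | 1-[(2S,3S)-3-methyltetrahydrofuran-2-yl]ethanone | C[C@H]1CCO[C@@H]1C(C)=O | intermediate
32 | (2S)-2-[(2S,3S)-3-methyltetrahydrofuran-2-yl]but-3-yn-2-ol | C[C@H]1CCO[C@@H]1[C@@](C)(O)C#C | intermediate
33 | triethyl{[(2S)-2-[(2S,3S)-3-methyltetrahydrofuran-2-yl]but-3-yn-2-yl]oxy}silane | C[C@H]1CCO[C@@H]1[C@@](C)(O[Si](CC)(CC)CC)C#C | intermediate
34 | tributyl{(1E,3S)-3-[(2S,3S)-3-methyltetrahydrofuran-2-yl]-3-(triethylsilyloxy)but-1-en-1-yl}stannane | C[C@H]1CCO[C@@H]1[C@@](C)(O[Si](CC)(CC)CC)/C=C/[Sn](CCCC)(CCCC)CCCC | intermediate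
35 | (7R,8R,8aS)-8-(tert-butyldimethylsilyloxy)-7-methyl-6,7-bis(triethylsilyloxy)-1,7,8,8a-tetrahydro-3H-isochromen-3-one | O=C1C=C2C=C(O[Si](CC)(CC)CC)[C@](C)(O[Si](CC)(CC)CC)[C@H](O[Si](C)(C)C(C)(C)C)[C@@H]2CO1 | intermediate
36 | (1E,3S)-3-[(2S,3S)-3-methyltetrahydrofuran-2-yl]-3-(triethylsilyloxy)but-1-en-1-yllithium | C[C@H]1CCO[C@@H]1[C@@](C)(O[Si](CC)(CC)CC)/C=C/[Li] | intermediate
37 | lithium lactolate from addition of 36 to C3 of 35 (mixture at C3) | C[C@H]1CCO[C@@H]1[C@@](C)(O[Si](CC)(CC)CC)/C=C/C1(O[Li])C=C2C=C(O[Si](CC)(CC)CC)[C@](C)(O[Si](CC)(CC)CC)[C@H](O[Si](C)(C)C(C)(C)C)[C@@H]2CO1 | intermediate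
38 | (7R,8R,8aS)-8-(tert-butyldimethylsilyloxy)-7-methyl-3-{(1E,3S)-3-[(2S,3S)-3-methyltetrahydrofuran-2-yl]-3-(triethylsilyloxy)but-1-en-1-yl}-7-(triethylsilyloxy)-8,8a-dihydro-1H-isochromen-6(7H)-one | C[C@H]1CCO[C@@H]1[C@@](C)(O[Si](CC)(CC)CC)/C=C/C1=CC2=CC(=O)[C@](C)(O[Si](CC)(CC)CC)[C@H](O[Si](C)(C)C(C)(C)C)[C@@H]2CO1 | intermediate
39 | 5-chloro derivative of 38 | C[C@H]1CCO[C@@H]1[C@@](C)(O[Si](CC)(CC)CC)/C=C/C1=CC2=C(Cl)C(=O)[C@](C)(O[Si](CC)(CC)CC)[C@H](O[Si](C)(C)C(C)(C)C)[C@@H]2CO1 | intermediate
40 | (7R,8R,8aS)-5-chloro-7,8-dihydroxy-3-{(1E,3S)-3-hydroxy-3-[(2S,3S)-3-methyltetrahydrofuran-2-yl]but-1-en-1-yl}-7-methyl-8,8a-dihydro-1H-isochromen-6(7H)-one | C[C@H]1CCO[C@@H]1[C@@](C)(O)/C=C/C1=CC2=C(Cl)C(=O)[C@](C)(O)[C@H](O)[C@@H]2CO1 | target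

## Step count and least certain steps

Total: 23 steps. Longest linear sequence: 16 steps (steps 1–12 and 20–23) from 1. Fragment 2 (stannane 34) takes 7 steps (13–19) from 20 and 21 and enters at step 21.

**Step 12 (key step).** The vinylic carbon C5 may migrate faster than the oxygen-bearing C8, so that the unconjugated isomer accumulates if equilibration is slow. The aluminium alkoxide may also open the δ-lactone, or the C4a=C5 double bond may move into conjugation with the lactone before the shift; the latter would make C5 a good migrating group. The fallback runs the ring enlargement before the lactone exists. It sets out from 16, which has neither a lactone nor an acidic C4 hydrogen. The same aluminium alkoxide should give the ring-enlarged tris-silyl ketol F1. Buffered HF·pyridine then frees the two primary alcohols to give diol F2, and TEMPO/PhI(OAc)2 lactonisation returns to the route at 19.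

**Step 21.** The alkenyllithium may add a second time after the lactolate opens to the keto alkoxide. It may also attack silicon of the dienol ether, or remove the γ-hydrogen at C8a. The fallback changes the bond-forming reaction to a cross-coupling and hides the ketone by reduction. It sets out from 19.
- NaBH4/CeCl3 gives the allylic diol F3, and TESOTf the bis-silyl ether F4.
- KN(SiMe3)2 and (PhO)2P(O)Cl now enolise the lactone alone and give the ketene acetal phosphate F5.
- Stille coupling with 34 (Pd(PPh3)4, LiCl, CuI) gives the triene F6.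
- PPTS in wet THF removes the secondary allylic silyl ether to give the allylic alcohol F7, and MnO2 oxidation rejoins the route at 38.

**Step 5.** The α-alkoxymethyllithium has to reach C8a on the concave face next to the dioxolane. A [1,2]-shift or protonation may compete with the [2,3]-shift. The fallback delivers the carbon by another sigmatropic process. It sets out from 6, which is heated with N,N-dimethylformamide dimethyl acetal in xylene. The alkoxy(amino)carbene formed rearranges [2,3] on the same face and gives the dimethylamide F8. LiBHEt3 reduces the amide to the primary alcohol and returns to 9.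

**Step 2.** The β-silyloxyethylborane 4 may lose ethylene by β-elimination before transmetalation. The enone may also decompose under the aqueous base. The fallback brings C4 and C3 in at the ester level and reduces afterwards. It sets out from 2. Negishi coupling with BrZnCH2CO2C(CH3)3 (Pd(PPh3)4, THF) gives the tert-butyl ester F9. Excess (i-Bu)2AlH at −78 °C reduces the ketone from the convex face and the ester, which gives the diol F10. Silylation of the primary hydroxyl (TBSCl, imidazole) returns to 6.

**Step 22.** Chlorination may occur at C4 or on the side-chain diene instead of C5, or twice. The fallback chlorinates before the side chain is attached. It sets out from 19. The dienolate formed with two equivalents of LiN(SiMe3)2 is chlorinated by N-chlorosuccinimide at the α-carbon C5 and reconjugates to the 5-chloro dione F11. TESOTf/Et3N gives the chloro dienol ether F12. Addition of 36 as in step 21 returns to the route at 39.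

## Further compounds

F1 | step 12 | (4S,5R,6R)-5-(tert-butyldimethylsilyloxy)-3-[2-(tert-butyldimethylsilyloxy)ethyl]-4-[(tert-butyldimethylsilyloxy)methyl]-6-hydroxy-6-methylcyclohex-2-en-1-one | CC(C)(C)[Si](C)(C)OCCC1=CC(=O)[C@](C)(O)[C@H](O[Si](C)(C)C(C)(C)C)[C@@H]1CO[Si](C)(C)C(C)(C)C
F2 | step 12 | (4S,5R,6R)-5-(tert-butyldimethylsilyloxy)-6-hydroxy-3-(2-hydroxyethyl)-4-(hydroxymethyl)-6-methylcyclohex-2-en-1-one | OCCC1=CC(=O)[C@](C)(O)[C@H](O[Si](C)(C)C(C)(C)C)[C@@H]1CO
F3 | step 21 | 6-hydroxy derivative of 19 from reduction of the C6 ketone (mixture at C6) | O=C1CC2=CC(O)[C@](C)(O)[C@H](O[Si](C)(C)C(C)(C)C)[C@@H]2CO1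
F4 | step 21 | 6,7-bis(triethylsilyl) ether of F3 | O=C1CC2=CC(O[Si](CC)(CC)CC)[C@](C)(O[Si](CC)(CC)CC)[C@H](O[Si](C)(C)C(C)(C)C)[C@@H]2CO1
F5 | step 21 | diphenyl phosphate of the lactone enol of F4 (ketene acetal phosphate at C3) | O=P(Oc1ccccc1)(Oc1ccccc1)OC1=CC2=CC(O[Si](CC)(CC)CC)[C@](C)(O[Si](CC)(CC)CC)[C@H](O[Si](C)(C)C(C)(C)C)[C@@H]2CO1
F6 | step 21 | C3-alkenyl 1H-isochromene with a 6-triethylsilyloxy group (coupling product of F5 and 34) | C[C@H]1CCO[C@@H]1[C@@](C)(O[Si](CC)(CC)CC)/C=C/C1=CC2=CC(O[Si](CC)(CC)CC)[C@](C)(O[Si](CC)(CC)CC)[C@H](O[Si](C)(C)C(C)(C)C)[C@@H]2CO1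
F7 | step 21 | 6-hydroxy compound from F6 (C6 allylic alcohol) | C[C@H]1CCO[C@@H]1[C@@](C)(O[Si](CC)(CC)CC)/C=C/C1=CC2=CC(O)[C@](C)(O[Si](CC)(CC)CC)[C@H](O[Si](C)(C)C(C)(C)C)[C@@H]2CO1
F8 | step 5 | N,N-dimethylamide corresponding to 9 (CON(CH3)2 in place of CH2OH, cis to the dioxolane oxygens) | CC1(C)O[C@@H]2[C@H](C(=O)N(C)C)C(CCO[Si](C)(C)C(C)(C)C)=C[C@@H]2O1
F9 | step 2 | tert-butyl 2-[(3aR,6aR)-2,2-dimethyl-4-oxo-3a,6a-dihydro-4H-cyclopenta[d][1,3]dioxol-5-yl]acetate | CC1(C)O[C@@H]2C=C(CC(=O)OC(C)(C)C)C(=O)[C@@H]2O1
F10 | step 2 | (3aS,4S,6aR)-5-(2-hydroxyethyl)-2,2-dimethyl-4,6a-dihydro-3aH-cyclopenta[d][1,3]dioxol-4-ol | CC1(C)O[C@@H]2C=C(CCO)[C@H](O)[C@@H]2O1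
F11 | step 22 | 5-chloro derivative of 19 | O=C1CC2=C(Cl)C(=O)[C@](C)(O)[C@H](O[Si](C)(C)C(C)(C)C)[C@@H]2CO1
F12 | step 22 | 5-chloro derivative of 35 | O=C1C=C2C(Cl)=C(O[Si](CC)(CC)CC)[C@](C)(O[Si](CC)(CC)CC)[C@H](O[Si](C)(C)C(C)(C)C)[C@@H]2CO1
A1 | alternative 1 | 7,8-O-isopropylidene derivative of 40 | C[C@H]1CCO[C@@H]1[C@@](C)(O)/C=C/C1=CC2=C(Cl)C(=O)[C@]3(C)OC(C)(C)O[C@@H]3[C@@H]2CO1
A2 | alternative 1 | seco precursor of A1 with a C3 ketone and a C1 acetoxymethyl group at C8a (either C8a epimer) | C[C@H]1CCO[C@@H]1[C@@](C)(O)/C=C/C(=O)CC1=C(Cl)C(=O)[C@]2(C)OC(C)(C)O[C@@H]2C1COC(C)=O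
A3 | alternative 1 | methylene dienone from A2 by loss of acetic acid (C8a=C1 exocyclic) | C[C@H]1CCO[C@@H]1[C@@](C)(O)/C=C/C(=O)CC1=C(Cl)C(=O)[C@]2(C)OC(C)(C)O[C@@H]2C1=C
A4 | alternative 2 | 5-deschloro 40 as its C8 triethylsilyl ether | C[C@H]1CCO[C@@H]1[C@@](C)(O)/C=C/C1=CC2=CC(=O)[C@](C)(O)[C@H](O[Si](CC)(CC)CC)[C@@H]2CO1
A5 | alternative 2 | 4-(formylmethylene)-3,4-dihydro-2H-pyran carrying the C8 silyloxy C7 methyl ketone chain at C8a (keto aldehyde precursor of A4) | C[C@H]1CCO[C@@H]1[C@@](C)(O)/C=C/C1=C/C(=C/C=O)[C@@H](CO1)[C@@H](O[Si](CC)(CC)CC)C(C)=O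
A6 | alternative 3 | 5-deschloro 40 as its 7,8-acetonide and side-chain triethylsilyl ether | C[C@H]1CCO[C@@H]1[C@@](C)(O[Si](CC)(CC)CC)/C=C/C1=CC2=CC(=O)[C@]3(C)OC(C)(C)O[C@@H]3[C@@H]2CO1
A7 | alternative 3 | 4-methylene-3,4-dihydro-2H-pyran carrying the acetonide-protected C6 carboxylic acid at C8a (acid precursor of A6) | C[C@H]1CCO[C@@H]1[C@@](C)(O[Si](CC)(CC)CC)/C=C/C1=CC(=C)[C@@H](CO1)[C@H]1OC(C)(C)O[C@@]1(C)C(=O)O
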